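## Structural features

Seco-guaiane numbering is used throughout: ring carbons C1, C5, C6, C7, C8, C9, C10; chain C2, C3, C4, C15 on C1; lactone carbons C11, C12, C13; methyl C14 on C10.

The target is a cis-fused cyclohepta[b]furan-2-one: a cycloheptane fused through C6–C7 to an α-methyl-γ-butyrolactone (O on C6, C11 on C7). C1 is a fully substituted carbinol that carries the (E)-but-2-enoyl chain. C5 carries the (Z)-2-methylbut-2-enoate (angelate), C9 a free secondary hydroxyl and C10 a methyl group; only C8 is a methylene. Six ring stereocentres are contiguous (C9, C10, C1, C5, C6, C7) and C11 is the seventh. On one face (β) lie C5–O, C9–O and the acyl chain; on the other (α) lie C1–OH, C6–O, C7–C11 and the C10 methyl. H6, H7 and H11 are all cis, so the C13 methyl sits on the concave face of the lactone. The oxygens on C6 and C9 are 1,4-related across C7–C8 and trans to each other. Fragile groups are the angelate (Z to E isomerisation, acyl migration), the α'-hydroxy enone (oxa-Michael closure, α-ketol shift under base) and the epimerisable C11. The real difficulty is the seven-membered ring with six contiguous stereocentres, including a quaternary carbinol flanked by two stereocentres and a hindered secondary angelate beside it.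

## Logic of the disconnections

**22 to 20.** The lactone oxygen–C6 bond is cut and C6 is reconnected to the oxygen on C9, giving the oxygen-bridged bicycle 20. The cut is made there because C6–O and C9–O are 1,4-trans: one oxygen held on the β face of both carbons, opened by one SN2 attack of the C12 carboxyl on C6 from the α face, gives the α lactone oxygen and the β hydroxyl on C9 together. The gain is a rigid 8-oxabicyclo[3.2.1]octane in which C9–OH is masked, so the angelate can be in place before the last step and no protecting group is needed. The demand is that the arm on C7 is endo (anti to the bridge oxygen) and that the ether can be activated without harming the angelate and the enone.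

**20 to 18 and 19.** The C3=C4 double bond is cut (cross-metathesis). This lets the smallest acyl-anion equivalent be used at the hindered ketone. The demand is that the trisubstituted angelate alkene stays out of the metathesis.

**18 to 15 and 16.** The C1–C2 bond is cut. In 15 C1 is the ketone of the three-carbon bridge, whose endo face is covered, so addition from the exo face sets C1 with the chain equatorial and the hydroxyl axial. The demand is chemoselective addition to the ketone beside an ester.

**15 to 12 and 13.** The alkyl C5–O bond of the angelate is cut, with inversion. The hindered angelate is thus brought in as a nucleophile at a carbon activated by the neighbouring ketone, and the equatorial oxygen delivered by the cycloaddition is turned into the axial one required. The demand is clean SN2 without epimerisation of the α-acyloxy ketone.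

**12 to 10.** Functional-group step: C7–H and C8–H are removed to give the C7=C8 alkene and the C5 hydroxyl is returned to its 1-phenylethyl ether. Forward, hydrogen must arrive from the exo face (arm endo, C7 set) without moving the double bond toward C11.

**10 to 3 and 8.** The C5–C6 and C9–C10 bonds are cut, a (4+3) disconnection. All seven ring carbons, each with its final substituent atom (O on C5, bridge O on C6 and C9, C=O at C1, methyl on C10, C11 arm on C7), come from two small pieces. The demands are the regiochemistry (alkoxy carbon to the furan carbon beside the arm), equatorial alkoxy and methyl groups, and facial control by the auxiliary.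

**8 to 7 to 5 and 6; 5 to 4.** Standard enol silane formation, transacetalisation and methylation; no strategic content.

**3 to 2 to 1.** Esterification and an enantioselective α-methylation that buys C11.

## Other disconnections considered

**Alternative 1:** (the first that comes to mind) cut C9=C10 after a hydroboration transform and close the ring by ring-closing metathesis of the acyclic diene A1 to the cycloheptene A2, then hydroborate the trisubstituted alkene to set C9 and C10. A1 needs C1, C5, C6, C7 and C11 set one by one on an open chain, with the quaternary carbinol directly beside the 1,1-disubstituted alkene that must enter the metathesis. Closure to a trisubstituted cycloheptene next to a fully substituted carbon should be slow, and the later hydroboration of a flexible ring has no strong facial bias. The chosen plan lets one rigid bicycle relay C1, C7, C9 and C10 and needs roughly half as many steps.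

**Alternative 2:** the same cycloaddition type in the other orientation: ketone at C7, alkoxy on C6, oxygen bridge between C5 and C9, from furan A3 to cycloadduct A4. In the target C5–O and C9–O are cis, so the single bridge oxygen can serve only one of them; the other would have to be removed by β-elimination and put back on a flexible cycloheptenone. A4 also brings none of the C10 methyl, the C1 substituents or the C11 arm, and its two alkene carbons would have to be told apart by reagent control. In the chosen orientation the bridge spans the trans pair C6/C9, so one SN2 opening uses the oxygen productively.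

**Alternative 3:** dearomatisation: [4+2] addition of singlet oxygen to tropone A5 to give the endoperoxide A6, which would place the cis oxygens on C5 and C9 and the C6 ketone in one step. A6 is racemic with no handle for absolute configuration, and the peroxide is base-sensitive. The remaining C1=C10 alkene must accept the methyl group and the quaternary carbinol with regio- and facial control that this flat diene system does not offer. The oxygen-bridged bicycle of the chosen plan does offer it.

Key step: step 6

Assumption: the (1R)-1-phenylethyl acetal and the chosen enantiomer of the chiral lithium amide are taken to induce the configurations drawn, and the alkoxy group is taken to end equatorial; with the opposite sense of induction the mirror-image alcohol or amide would be used and nothing else changes.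

## Steps

Step 1
Reactants: 1 2-(furan-3-yl)acetic acid
Product: 2 (2R)-2-(furan-3-yl)propanoic acid
Conditions: n-BuLi (4 equiv), C2-symmetric chiral tetramine (two 1-phenyl-2-piperidinoethylamine units joined by a trimethylene tether; enantiomer giving the R acid), THF, 0 to −78 °C; MeI; aq. HCl (amine recovered)
Reagents that add atoms: iodomethane, CI
Why: Enantioselective alkylation of the dilithium enediolate of an arylacetic acid in a mixed aggregate with a chiral lithium amide (traceless auxiliary); the amide shields one enolate face, so methylation should create C11 as R.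

Step 2
Reactants: 2 (2R)-2-(furan-3-yl)propanoic acid
Product: 3 tert-butyl (2R)-2-(furan-3-yl)propanoate
Conditions: Me2NCH(Ot-Bu)2, toluene, 80 °C
Reagents that add atoms: N,N-dimethylformamide di-tert-butyl acetal, CN(C)C(OC(C)(C)C)OC(C)(C)C
Why: Esterification by O-alkylation of the carboxylate with the amide acetal; the neutral conditions should spare the acid-sensitive furan and the α-stereocentre.

Step 3
Reactants: 4 1,1-dimethoxypropan-2-one
Product: 5 1,1-dimethoxybutan-2-one
Conditions: LiN(i-Pr)2, THF, −78 °C; MeI, −78 to −40 °C
Reagents that add atoms: iodomethane, CI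
Why: Kinetic enolate alkylation; deprotonation should occur only at the methyl group because the acetal CH is hindered and its enolate is destabilised by the two alkoxy groups.

Step 4
Reactants: 5 1,1-dimethoxybutan-2-one; 6 (1R)-1-phenylethanol
Product: 7 1-methoxy-1-[(1R)-1-phenylethoxy]butan-2-one (both configurations at the acetal carbon)
Conditions: pyridinium p-toluenesulfonate (cat.), cyclohexane, 50 °C, MeOH removed (5 Å sieves)
Reagents that add atoms: none
Why: Acid-catalysed transacetalisation driven by removal of methanol; both acetal epimers are usable because that carbon becomes planar in step 6.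

Step 5
Reactants: 7 1-methoxy-1-[(1R)-1-phenylethoxy]butan-2-one
Product: 8 triethyl{[(2Z)-1-methoxy-1-[(1R)-1-phenylethoxy]but-2-en-2-yl]oxy}silane
Conditions: LiN(i-Pr)2, Et3SiCl, THF, −78 °C
Reagents that add atoms: chlorotriethylsilane, CC[Si](Cl)(CC)CC
Why: Kinetic enolisation of an ethyl ketone next to a bulky α-substituent should give the Z enolate, trapped on oxygen as the silyl enol ether.

Step 6
Reactants: 3 tert-butyl (2R)-2-(furan-3-yl)propanoate; 8 triethyl{[(2Z)-1-methoxy-1-[(1R)-1-phenylethoxy]but-2-en-2-yl]oxy}silane
Product: 10 tert-butyl (2R)-2-[(1R,2S,4R,5S)-2-methyl-3-oxo-4-[(1R)-1-phenylethoxy]-8-oxabicyclo[3.2.1]oct-6-en-6-yl]propanoate (methyl and alkoxy both equatorial, trans to the oxygen bridge; bicycle C1, C2, C3, C4, C5, C6, C7 = target C9, C10, C1, C5, C6, C7, C8), via silyloxyallyl cation 9 (not isolated)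
Conditions: TMSOTf (0.1 equiv), CH2Cl2, −95 to −78 °C; then Et3N, aq. NaHCO3
Reagents that add atoms: none
Why: The silyl triflate ionises the mixed acetal (methoxide leaves as its silyl ether) to the Z-configured 1-alkoxy-2-silyloxyallyl cation 9, and the closest known reaction type is the silyl-triflate-promoted (4+3) cycloaddition of silyl enol ethers of α-keto acetals with furans. The most nucleophilic furan carbon, C2 beside the alkyl arm, attacks the oxocarbenium carbon (bond C5–C6), and the silyl enol ether carbon then closes onto the resulting 2H-furanium ion at the other α-carbon (bond C9–C10), which closes the seven-membered carbocycle in a 4-carbon plus 3-carbon mode and leaves the furan oxygen as a one-atom bridge. C6 and C9 become cis bridgeheads because both bonds form on the same furan face. The alkoxy group on C5 and the methyl on C10 should end equatorial because the W-shaped (Z,Z) cation reacts through the compact transition state. The absolute sense comes from the 1-phenylethyl group, whose phenyl ring shields one face of the oxocarbenium ion. C11 is a spectator. The step needs regioselectivity (secured by the electronic bias of the 3-alkylfuran toward attack at C2 and by the strongly polarised cation), facial selectivity (auxiliary) and suppression of simple furan alkylation (very low temperature).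

Step 7
Reactants: 10 tert-butyl (2R)-2-[(1R,2S,4R,5S)-2-methyl-3-oxo-4-[(1R)-1-phenylethoxy]-8-oxabicyclo[3.2.1]oct-6-en-6-yl]propanoate
Product: 12 tert-butyl (2R)-2-[(1R,2S,4R,5S,6S)-4-hydroxy-2-methyl-3-oxo-8-oxabicyclo[3.2.1]octan-6-yl]propanoate (arm endo, hydroxyl equatorial), via saturated phenylethyl ether 11 (not isolated)
Conditions: H2 (1 atm), [Ir(cod)(PCy3)(py)]PF6 (5 mol%), CH2Cl2, rt; then evaporation, H2 (1 atm), Pd(OH)2/C, EtOAc, rt
Reagents that add atoms: none
Why: Homogeneous hydrogenation should deliver H2 to the exo face (the face of the bridge oxygen, which can also bind the catalyst; the endo face is covered by the three-carbon bridge), placing the arm endo and setting C7. The cationic iridium catalyst is chosen to avoid the allylic isomerisation that would scramble C11. Hydrogenolysis then removes the benzylic auxiliary.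

Step 8
Reactants: 12 tert-butyl (2R)-2-[(1R,2S,4R,5S,6S)-4-hydroxy-2-methyl-3-oxo-8-oxabicyclo[3.2.1]octan-6-yl]propanoate; 13 angelic acid [(2Z)-2-methylbut-2-enoic acid]
Product: 15 (1R,2S,4S,5S,6S)-6-[(2R)-1-tert-butoxy-1-oxopropan-2-yl]-2-methyl-3-oxo-8-oxabicyclo[3.2.1]octan-4-yl (2Z)-2-methylbut-2-enoate (angelate axial, cis to the oxygen bridge), via triflate 14 (not isolated)
Conditions: Tf2O, pyridine, CH2Cl2, −40 °C; then Cs[O2CC(CH3)=CHCH3] (from 13, Cs2CO3, MeOH; dried), 18-crown-6, MeCN, −20 °C to rt
Reagents that add atoms: trifluoromethanesulfonic anhydride, O=S(=O)(OS(=O)(=O)C(F)(F)F)C(F)(F)F (supplies the triflate group of 14; no atom of it remains in 15)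
Why: Triflation, then SN2 displacement by carboxylate at a carbon activated by the adjacent carbonyl; attack along the open exo (axial) trajectory inverts C5 to the required configuration and installs the angelate without acylating a hindered alcohol. Elimination toward the bridgehead C6 is not available, and carboxylate alkylation should not isomerise the Z alkene.

Step 9
Reactants: 15 (1R,2S,4S,5S,6S)-6-[(2R)-1-tert-butoxy-1-oxopropan-2-yl]-2-methyl-3-oxo-8-oxabicyclo[3.2.1]octan-4-yl (2Z)-2-methylbut-2-enoate; 16 methoxyallene (1-methoxypropa-1,2-diene)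
Product: 18 (1R,2S,3S,4S,5S,6S)-6-[(2R)-1-tert-butoxy-1-oxopropan-2-yl]-3-hydroxy-2-methyl-3-(prop-2-enoyl)-8-oxabicyclo[3.2.1]octan-4-yl (2Z)-2-methylbut-2-enoate, via allenyl ether adduct 17 (not isolated)
Conditions: 16, n-BuLi, THF, −40 °C; then 15, −78 °C; then 5% aq. H2SO4, THF, 0 °C
Reagents that add atoms: water, O
Why: 1,2-Addition of a small, linear alkoxyallenyllithium (an acryloyl anion equivalent) to the ketone from the exo face, the endo face being blocked by the ethano bridge and its arm, should give the tertiary alcohol with C2 equatorial and the hydroxyl axial (C1 set). Acyl migration is not possible across the trans-diaxial C1–O/C5–O pair, and dilute acid hydrolyses the enol ether to the vinyl ketone.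

Step 10
Reactants: 18 (1R,2S,3S,4S,5S,6S)-6-[(2R)-1-tert-butoxy-1-oxopropan-2-yl]-3-hydroxy-2-methyl-3-(prop-2-enoyl)-8-oxabicyclo[3.2.1]octan-4-yl (2Z)-2-methylbut-2-enoate; 19 (Z)-but-2-ene
Product: 20 (1R,2S,3S,4S,5S,6S)-3-[(2E)-but-2-enoyl]-6-[(2R)-1-tert-butoxy-1-oxopropan-2-yl]-3-hydroxy-2-methyl-8-oxabicyclo[3.2.1]octan-4-yl (2Z)-2-methylbut-2-enoate
Conditions: 19 (excess), second-generation Grubbs catalyst RuCl2(PCy3)(H2IMes)(=CHPh) (5 mol%), CH2Cl2, 40 °C, sealed tube
Reagents that add atoms: none
Why: Cross-metathesis of a vinyl ketone with an excess of a simple internal alkene should give the E enone; the trisubstituted, conjugated angelate alkene is too hindered and electron-poor to take part.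

Step 11
Reactants: 20 (1R,2S,3S,4S,5S,6S)-3-[(2E)-but-2-enoyl]-6-[(2R)-1-tert-butoxy-1-oxopropan-2-yl]-3-hydroxy-2-methyl-8-oxabicyclo[3.2.1]octan-4-yl (2Z)-2-methylbut-2-enoate
Product: 22 CNP0183494.1, (3R,3aS,5R,6S,7S,8S,8aR)-7-[(2E)-but-2-enoyl]-5,7-dihydroxy-3,6-dimethyl-2-oxooctahydro-2H-cyclohepta[b]furan-8-yl (2Z)-2-methylbut-2-enoate, via bis-silyl ether 21 (not isolated)
Conditions: TMSOTf (4 equiv), 2,6-di-tert-butyl-4-methylpyridine (2.5 equiv), CH2Cl2, −40 to 0 °C; then 1 M HCl, THF, 0 °C
Reagents that add atoms: trimethylsilyl trifluoromethanesulfonate, C[Si](C)(C)OS(=O)(=O)C(F)(F)F (supplies the silyl groups of 21; no atom of it remains in 22)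
Why: Lewis-acid-promoted lactonisation with cleavage of the oxygen bridge: the silyl triflate caps the tertiary hydroxyl, activates the bridging ether and unmasks the tert-butyl ester (isobutene lost), and the ester carbonyl oxygen of the endo arm attacks C6 anti to the C6–O bond (5-exo-tet SN2). This inverts C6, forms the cis-fused lactone and leaves the former bridge oxygen on C9 with retention. The closest relatives are the Lewis-acid lactonisation of tert-butyl esters onto epoxides and the anchimerically assisted acidolysis of oxanorbornane-type ethers by an endo carboxyl group; the hindered pyridine base removes triflic acid so that the angelate and the enone meet only a silyl Lewis acid.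

## Compound list

1 | 2-(furan-3-yl)acetic acid | OC(=O)Cc1ccoc1 | starting material
2 | (2R)-2-(furan-3-yl)propanoic acid | C[C@@H](C(=O)O)c1ccoc1 | intermediate
3 | tert-butyl (2R)-2-(furan-3-yl)propanoate | C[C@@H](C(=O)OC(C)(C)C)c1ccoc1 | intermediate
4 | 1,1-dimethoxypropan-2-one | CC(=O)C(OC)OC | starting material
5 | 1,1-dimethoxybutan-2-one | CCC(=O)C(OC)OC | intermediate
6 | (1R)-1-phenylethanol | C[C@@H](O)c1ccccc1 | starting material
7 | 1-methoxy-1-[(1R)-1-phenylethoxy]butan-2-one (both acetal epimers) | CCC(=O)C(OC)O[C@H](C)c1ccccc1 | intermediate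
8 | triethyl{[(2Z)-1-methoxy-1-[(1R)-1-phenylethoxy]but-2-en-2-yl]oxy}silane | C/C=C(\O[Si](CC)(CC)CC)C(OC)O[C@H](C)c1ccccc1 | intermediate
9 | [(2Z)-2-(triethylsilyloxy)but-2-en-1-ylidene][(1R)-1-phenylethyl]oxonium trifluoromethanesulfonate (alkoxy-substituted silyloxyallyl cation) | C/C=C(\O[Si](CC)(CC)CC)C=[O+][C@H](C)c1ccccc1.[O-]S(=O)(=O)C(F)(F)F | intermediate
10 | tert-butyl (2R)-2-[(1R,2S,4R,5S)-2-methyl-3-oxo-4-[(1R)-1-phenylethoxy]-8-oxabicyclo[3.2.1]oct-6-en-6-yl]propanoate | C[C@H](c3ccccc3)O[C@@H]1[C@H]2O[C@H](C=C2[C@@H](C)C(=O)OC(C)(C)C)[C@H](C)C1=O | intermediate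
11 | tert-butyl (2R)-2-[(1R,2S,4R,5S,6S)-2-methyl-3-oxo-4-[(1R)-1-phenylethoxy]-8-oxabicyclo[3.2.1]octan-6-yl]propanoate | C[C@H](c3ccccc3)O[C@@H]1[C@H]2O[C@H](C[C@H]2[C@@H](C)C(=O)OC(C)(C)C)[C@H](C)C1=O | intermediate
12 | tert-butyl (2R)-2-[(1R,2S,4R,5S,6S)-4-hydroxy-2-methyl-3-oxo-8-oxabicyclo[3.2.1]octan-6-yl]propanoate | O[C@@H]1[C@H]2O[C@H](C[C@H]2[C@@H](C)C(=O)OC(C)(C)C)[C@H](C)C1=O | intermediate
13 | angelic acid, (2Z)-2-methylbut-2-enoic acid | C/C=C(/C)C(=O)O | starting material
14 | tert-butyl (2R)-2-[(1R,2S,4R,5S,6S)-2-methyl-3-oxo-4-(trifluoromethanesulfonyloxy)-8-oxabicyclo[3.2.1]octan-6-yl]propanoate | FC(F)(F)S(=O)(=O)O[C@@H]1[C@H]2O[C@H](C[C@H]2[C@@H](C)C(=O)OC(C)(C)C)[C@H](C)C1=O | intermediate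
15 | (1R,2S,4S,5S,6S)-6-[(2R)-1-tert-butoxy-1-oxopropan-2-yl]-2-methyl-3-oxo-8-oxabicyclo[3.2.1]octan-4-yl (2Z)-2-methylbut-2-enoate | C/C=C(/C)C(=O)O[C@H]1[C@H]2O[C@H](C[C@H]2[C@@H](C)C(=O)OC(C)(C)C)[C@H](C)C1=O | intermediate
16 | methoxyallene (1-methoxypropa-1,2-diene) | COC=C=C | starting material
17 | (1R,2S,3S,4S,5S,6S)-6-[(2R)-1-tert-butoxy-1-oxopropan-2-yl]-3-hydroxy-3-(1-methoxypropa-1,2-dien-1-yl)-2-methyl-8-oxabicyclo[3.2.1]octan-4-yl (2Z)-2-methylbut-2-enoate | C/C=C(/C)C(=O)O[C@H]1[C@H]2O[C@H](C[C@H]2[C@@H](C)C(=O)OC(C)(C)C)[C@H](C)[C@@]1(O)C(OC)=C=C | intermediate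
18 | (1R,2S,3S,4S,5S,6S)-6-[(2R)-1-tert-butoxy-1-oxopropan-2-yl]-3-hydroxy-2-methyl-3-(prop-2-enoyl)-8-oxabicyclo[3.2.1]octan-4-yl (2Z)-2-methylbut-2-enoate | C/C=C(/C)C(=O)O[C@H]1[C@H]2O[C@H](C[C@H]2[C@@H](C)C(=O)OC(C)(C)C)[C@H](C)[C@@]1(O)C(=O)C=C | intermediate
19 | (Z)-but-2-ene | C/C=C\C | starting material
20 | (1R,2S,3S,4S,5S,6S)-3-[(2E)-but-2-enoyl]-6-[(2R)-1-tert-butoxy-1-oxopropan-2-yl]-3-hydroxy-2-methyl-8-oxabicyclo[3.2.1]octan-4-yl (2Z)-2-methylbut-2-enoate | C/C=C(/C)C(=O)O[C@H]1[C@H]2O[C@H](C[C@H]2[C@@H](C)C(=O)OC(C)(C)C)[C@H](C)[C@@]1(O)C(=O)/C=C/C | intermediate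
21 | bis(trimethylsilyl) ether of 22 (silyl groups on the C1 and C9 oxygens) | C/C=C(/C)C(=O)O[C@H]1[C@@H]2OC(=O)[C@H](C)[C@@H]2C[C@@H](O[Si](C)(C)C)[C@H](C)[C@@]1(O[Si](C)(C)C)C(=O)/C=C/C | intermediate
22 | CNP0183494.1, (3R,3aS,5R,6S,7S,8S,8aR)-7-[(2E)-but-2-enoyl]-5,7-dihydroxy-3,6-dimethyl-2-oxooctahydro-2H-cyclohepta[b]furan-8-yl (2Z)-2-methylbut-2-enoate | C/C=C(/C)C(=O)O[C@H]1[C@@H]2OC(=O)[C@H](C)[C@@H]2C[C@@H](O)[C@H](C)[C@@]1(O)C(=O)/C=C/C | target

## Step count and least certain steps

Total step count: 11. Longest linear sequence: 9 (steps 3, 4, 5, 6, 7, 8, 9, 10, 11).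

**Step 6 (key step).** Most likely to go wrong is formation of the first bond at the other furan α-carbon, because the branched arm crowds C2; this would transpose the arm relative to the methyl/alkoxy pattern. Arrest after the first bond (furan alkylation with rearomatisation) and incomplete facial control by the auxiliary are the next concerns. The axial or equatorial position of the alkoxy group is a further uncertainty; an axial alkoxy group would make the inversion of step 8 unnecessary. Fallback: set out from 8 and use commercial 3-bromofuran as the diene. The halogen is small and directs electrophiles to the adjacent α-carbon, so the same (4+3) reaction should give the bromo cycloadduct F1. A Negishi coupling of this vinyl bromide with the Reformatsky reagent BrZnCH(CH3)CO2t-Bu (Pd(dba)2, 1,2,3,4,5-pentaphenyl-1'-(di-tert-butylphosphino)ferrocene, THF) attaches the arm and gives 10 together with its C11 epimer F2. The two are separated, and F2 can be returned to the mixture through its lithium dienolate. The route is rejoined at 10.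

**Step 11.** Most likely to go wrong is that the ether bridge does not open under conditions the α'-hydroxy enone tolerates. Opening by attack at C9 (six-membered lactone) or acid-induced oxa-Michael closure of the hydroxy enone could also compete, since C6 is deactivated by the neighbouring ester. Fallback: set out from 15 and postpone the enone. 1-Ethoxyvinyllithium, CH2=C(OEt)Li, adds to 15 to give the enol ether adduct F3, and dilute acid gives the methyl ketone F4. F4 carries no acid-sensitive chain and can be exposed to much stronger acid (TfOH, CH2Cl2, rt) to give the keto lactone F5. Soft enolisation (TMSOTf, Et3N) gives the tris-silyl compound F6, a Mukaiyama aldol addition to acetaldehyde (BF3·OEt2, −78 °C) gives the aldol F7, and mesylation–elimination (MsCl, Et3N) rejoins the route at 21.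

**Step 8.** Most likely to go wrong is loss of the α-keto triflate by ionisation or rearrangement before the hindered, weakly nucleophilic carboxylate displaces it, or epimerisation at C5 with the carboxylate acting as a base. Fallback: set out from 12. A Mitsunobu reaction with chloroacetic acid (PPh3, DIAD) inverts C5 under neutral conditions to give the chloroacetate F8. Thiourea with NaHCO3 removes the chloroacetyl group to give the axial alcohol F9. A Yamaguchi esterification with the mixed anhydride of 13 and 2,4,6-trichlorobenzoyl chloride (Et3N, toluene, 80 °C) rejoins the route at 15.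

**Step 9.** Most likely to go wrong is enolisation of the hindered ketone toward C10, or attack at the neighbouring angelate carbonyl, because the axial ester crowds the exo face. Fallback: set out from 12 and prepare the axial alcohol F9 as described for step 8. The allenyllithium is added to F9, whose lithium alkoxide is smaller than the ester and can guide the reagent, to give the allenyl diol F10. Acylation of its secondary hydroxyl with the mixed anhydride of 13 rejoins the route at 17, which is hydrolysed to 18 as in step 9.

**Step 7.** Most likely to go wrong is migration of the C7=C8 double bond into conjugation with the ester before hydrogen is delivered, which would erode C11; incomplete hydrogenolysis is the lesser concern. Fallback: set out from 10 and reduce the alkene without a metal, using diimide generated from dipotassium azodicarboxylate (KO2C–N=N–CO2K) and acetic acid. This concerted syn transfer from the exo face cannot isomerise the alkene. 11 is isolated and then hydrogenolysed alone to 12; no new compound is involved.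

## Further compounds

F1 | step 6 | 6-bromo analogue of 10 (bromine in place of the propanoate arm, ring stereocentres as in 10) | C[C@H](c3ccccc3)O[C@@H]1[C@H]2O[C@H](C=C2Br)[C@H](C)C1=O
F2 | step 6 | C11 epimer of 10 [(2S)-propanoate] | C[C@H](c3ccccc3)O[C@@H]1[C@H]2O[C@H](C=C2[C@H](C)C(=O)OC(C)(C)C)[C@H](C)C1=O
F3 | step 11 | 1-ethoxyvinyl adduct of 15 (tertiary alcohol at C1, ring stereocentres as in 17) | C/C=C(/C)C(=O)O[C@H]1[C@H]2O[C@H](C[C@H]2[C@@H](C)C(=O)OC(C)(C)C)[C@H](C)[C@@]1(O)C(=C)OCC
F4 | step 11 | methyl ketone analogue of 18 (acetyl in place of prop-2-enoyl) | C/C=C(/C)C(=O)O[C@H]1[C@H]2O[C@H](C[C@H]2[C@@H](C)C(=O)OC(C)(C)C)[C@H](C)[C@@]1(O)C(C)=O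
F5 | step 11 | acetyl analogue of 22 (acetyl in place of but-2-enoyl) | C/C=C(/C)C(=O)O[C@H]1[C@@H]2OC(=O)[C@H](C)[C@@H]2C[C@@H](O)[C@H](C)[C@@]1(O)C(C)=O
F6 | step 11 | tris(trimethylsilyl) derivative of F5 (two silyl ethers and the silyl enol ether of the acetyl group) | C/C=C(/C)C(=O)O[C@H]1[C@@H]2OC(=O)[C@H](C)[C@@H]2C[C@@H](O[Si](C)(C)C)[C@H](C)[C@@]1(O[Si](C)(C)C)C(=C)O[Si](C)(C)C
F7 | step 11 | 3-hydroxybutanoyl analogue of 21 (aldol, both epimers at the new carbinol) | C/C=C(/C)C(=O)O[C@H]1[C@@H]2OC(=O)[C@H](C)[C@@H]2C[C@@H](O[Si](C)(C)C)[C@H](C)[C@@]1(O[Si](C)(C)C)C(=O)CC(C)O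
F8 | step 8 | chloroacetate analogue of 15 (axial chloroacetoxy group on C5) | ClCC(=O)O[C@H]1[C@H]2O[C@H](C[C@H]2[C@@H](C)C(=O)OC(C)(C)C)[C@H](C)C1=O
F9 | step 8 | C5 epimer of 12 (axial hydroxyl, cis to the oxygen bridge) | O[C@H]1[C@H]2O[C@H](C[C@H]2[C@@H](C)C(=O)OC(C)(C)C)[C@H](C)C1=O
F10 | step 9 | de-angeloyl analogue of 17 (free hydroxyls on C1 and C5) | O[C@H]1[C@H]2O[C@H](C[C@H]2[C@@H](C)C(=O)OC(C)(C)C)[C@H](C)[C@@]1(O)C(OC)=C=C
F0 | step 7 | none | none
A1 | alternative 1 | acyclic metathesis precursor (lactone with allyl group on C7; C5 benzyl ether; C1 carbinol with isopropenyl group and dimethyl acetal) | O(Cc3ccccc3)[C@@H]([C@@H]2OC(=O)[C@H](C)[C@@H]2CC=C)[C@@](O)(C(C)=C)C(OC)OC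
A2 | alternative 1 | cycloheptene from ring-closing metathesis (C9=C10) | O(Cc3ccccc3)[C@H]1[C@@H]2OC(=O)[C@H](C)[C@@H]2CC=C(C)[C@@]1(O)C(OC)OC
A3 | alternative 2 | furan | c1ccoc1
A4 | alternative 2 | 2-[(1S)-1-phenylethoxy]-8-oxabicyclo[3.2.1]oct-6-en-3-one with the oxygen bridge between target C5 and C9 | C[C@@H](c3ccccc3)O[C@H]1[C@H]2C=C[C@H](O2)CC1=O
A5 | alternative 3 | tropone | O=c1cccccc1
A6 | alternative 3 | tropone endoperoxide, 8,9-dioxabicyclo[3.2.2]nona-3,6-dien-2-one (racemic) | O=C1C=CC2C=CC1OO2
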